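**Strategy.** Everything rests on cutting the bond between C4 of the oxolane ring and its benzylic CH2 (target numbering: O1, C2 aryl, C3, C4, C5). That carbon lies cis to the CH2O substituent on C3, and the route exploits this cis pair. The CH2 is hung on the C3 CH2O oxygen as a bromoacetate, so the SmI2-generated enolate can reach the C4 ketone only from its own face. One operation thus forms the C4–CH2 bond, a cis-fused δ-lactone and the C4 carbinol centre. The precursor is a trans-5-aryl-4-(bromoacetoxymethyl)oxolan-3-one, reached by anti-selective allenylindium addition and gold-catalysed oxidative cyclisation. Decarboxylative arylation later excises the lactone carbonyl and attaches the second guaiacyl ring.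

Key step: step 9

Assumption: amide 2 is taken as a purchasable reagent, and the transfer hydrogenation is assumed to discriminate alkynyl from CH2OSi as it does alkynyl from alkyl, so the (R,R) catalyst is specified for (S)-5 (the antipodal catalyst would be used if the sense proved opposite).

**Step 1**
Reactants: 1 ethynyltrimethylsilane; 2 2-[(tert-butyldimethylsilyl)oxy]-N-methoxy-N-methylacetamide
Product: 4 1-[(tert-butyldimethylsilyl)oxy]-4-(trimethylsilyl)but-3-yn-2-one, via lithium (trimethylsilyl)acetylide 3 (not isolated)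
Conditions: n-BuLi, THF, −78 °C; then 2, −78 to 0 °C; AcOH quench at −78 °C, then water
Reagents that add atoms: none
Why: Weinreb ketone synthesis, in which the N-methoxy-N-methylamide accepts a single equivalent of the lithium acetylide and releases the ynone only on the acidic quench, which also protonates the liberated amine before it can add to the ynone.

**Step 2**
Reactants: 4 1-[(tert-butyldimethylsilyl)oxy]-4-(trimethylsilyl)but-3-yn-2-one
Product: 5 (2S)-1-[(tert-butyldimethylsilyl)oxy]-4-(trimethylsilyl)but-3-yn-2-ol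
Conditions: Ru[(R,R)-TsDPEN](p-cymene) (2 mol %, from RuCl[(R,R)-TsDPEN](p-cymene) and KOH), i-PrOH, rt
Reagents that add atoms: none
Why: Noyori asymmetric transfer hydrogenation, in which the ruthenium hydride and ligand N–H deliver hydrogen to one ketone face by distinguishing the alkynyl from the saturated substituent, which should set the (S)-carbinol (S because CH2OSi outranks the alkynyl carbon) without touching the triple bond or the silyl groups.

**Step 3**
Reactants: 5 (2S)-1-[(tert-butyldimethylsilyl)oxy]-4-(trimethylsilyl)but-3-yn-2-ol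
Product: 6 (2S)-1-[(tert-butyldimethylsilyl)oxy]-4-(trimethylsilyl)but-3-yn-2-yl methanesulfonate
Conditions: MsCl, Et3N, CH2Cl2, −78 to −20 °C; used without chromatography
Reagents that add atoms: methanesulfonyl chloride, CS(=O)(=O)Cl
Why: O-sulfonylation of the secondary propargylic alcohol occurs at oxygen with retention, so the carbinol configuration is carried into the leaving group.

**Step 4**
Reactants: 6 (2S)-1-[(tert-butyldimethylsilyl)oxy]-4-(trimethylsilyl)but-3-yn-2-yl methanesulfonate; 7 4-(benzyloxy)-3-methoxybenzaldehyde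
Product: 9 (1S,2R)-1-[4-(benzyloxy)-3-methoxyphenyl]-2-{[(tert-butyldimethylsilyl)oxy]methyl}-4-(trimethylsilyl)but-3-yn-1-ol (anti), via allenylindium iodide mesylate 8 (not isolated)
Conditions: Pd(OAc)2 (5 mol %), PPh3 (5 mol %), InI (1.4 equiv), THF–HMPA 3:1, rt; any syn isomer removed by chromatography
Reagents that add atoms: none
Why: Palladium-catalysed umpolung propargylation, in which zerovalent palladium displaces the mesylate anti (SN2′), oxidative transmetalation with monovalent indium gives the configurationally stable allenylindium 8, and its cyclic SE2′ addition to the aldehyde places the aryl group away from the silyloxymethyl branch, so the anti (1S,2R) alcohol should form with net inversion at the former mesylate carbon.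

**Step 5**
Reactants: 9 (1S,2R)-1-[4-(benzyloxy)-3-methoxyphenyl]-2-{[(tert-butyldimethylsilyl)oxy]methyl}-4-(trimethylsilyl)but-3-yn-1-ol
Product: 10 (1S,2R)-1-[4-(benzyloxy)-3-methoxyphenyl]-2-{[(tert-butyldimethylsilyl)oxy]methyl}but-3-yn-1-ol
Conditions: K2CO3 (0.3 equiv), MeOH, rt
Reagents that add atoms: none
Why: Methoxide-mediated protodesilylation cleaves only the C(sp)–SiMe3 bond, the primary TBS ether and both stereocentres being stable to catalytic carbonate in methanol.

**Step 6**
Reactants: 10 (1S,2R)-1-[4-(benzyloxy)-3-methoxyphenyl]-2-{[(tert-butyldimethylsilyl)oxy]methyl}but-3-yn-1-ol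
Product: 11 (4R,5S)-5-[4-(benzyloxy)-3-methoxyphenyl]-4-{[(tert-butyldimethylsilyl)oxy]methyl}oxolan-3-one (trans)
Conditions: Ph3PAuNTf2 (5 mol %), 8-methylquinoline N-oxide (1.5 equiv), 1,2-dichloroethane, rt
Reagents that add atoms: 8-methylquinoline N-oxide, Cc1cccc2ccc[n+]([O-])c12
Why: Gold-catalysed oxidative cyclisation, in which the N-oxide transfers oxygen to the internal carbon of the gold-activated terminal alkyne and the electrophilic terminal carbon is trapped by the benzylic hydroxyl (formal O–H insertion, five-membered ring), the acid-free hindered oxidant sparing the electron-rich benzylic C–O bond so that the anti diad becomes the trans ring substitution.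

**Step 7**
Reactants: 11 (4R,5S)-5-[4-(benzyloxy)-3-methoxyphenyl]-4-{[(tert-butyldimethylsilyl)oxy]methyl}oxolan-3-one
Product: 12 (4R,5S)-5-[4-(benzyloxy)-3-methoxyphenyl]-4-(hydroxymethyl)oxolan-3-one
Conditions: HF·pyridine, THF–pyridine, 0 °C to rt; carried on crude
Reagents that add atoms: none
Why: Fluoride cleavage of the primary silyl ether under buffered, weakly acidic conditions avoids the basic medium that would provoke retro-aldol loss of formaldehyde or dehydration of the β-hydroxy ketone.

**Step 8**
Reactants: 12 (4R,5S)-5-[4-(benzyloxy)-3-methoxyphenyl]-4-(hydroxymethyl)oxolan-3-one; 13 bromoacetyl bromide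
Product: 14 [(2S,3R)-2-[4-(benzyloxy)-3-methoxyphenyl]-4-oxooxolan-3-yl]methyl bromoacetate (trans)
Conditions: 2,6-lutidine (1.5 equiv), CH2Cl2, −40 to 0 °C
Reagents that add atoms: none
Why: O-acylation of the primary alcohol by the acid bromide with a hindered weak base, which is too feeble to cause β-elimination of the new β-acyloxy ketone and is not readily quaternised by the bromoacetate, while C3 already sits in its thermodynamically preferred trans arrangement.

**Step 9**
Reactants: 14 [(2S,3R)-2-[4-(benzyloxy)-3-methoxyphenyl]-4-oxooxolan-3-yl]methyl bromoacetate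
Product: 16 (3S,3aR,7aS)-3-[4-(benzyloxy)-3-methoxyphenyl]-7a-hydroxyhexahydrofuro[3,4-c]pyran-6-one (cis-fused β-hydroxy δ-lactone), via samarium enolate 15 (not isolated)
Conditions: SmI2 (2.5 equiv, 0.1 M in THF), THF, −78 °C; then aqueous pH 7 buffer
Reagents that add atoms: none
Why: Two equivalents of divalent samarium reduce the C–Br bond to the trivalent samarium enolate 15, whose metal also binds the C4 ketone oxygen, and the enolate carbon then adds to that carbonyl in an intramolecular Reformatsky (aldol) reaction. The closest known reaction type is the SmI2-promoted cyclisation of β-(bromoacetoxy) ketones to β-hydroxy δ-lactones. The one ring formed is the six-membered lactone, closed in a 6-exo-trig (enolexo) mode through a chair-like chelated transition state. The new C4 stereocentre is controlled by the existing C3 centre, because the three-atom tether anchored on the C3 CH2O oxygen can span only the ketone face cis to that group, so the ring fusion is cis and the hydroxyl ends up trans to CH2O. The step needs chemoselectivity for C–Br reduction and aldol closure over ketyl formation, cleavage of the ring C5–O1 bond and loss of the β-acyloxy group; this is secured by the far easier reduction of an α-bromo ester than of a dialkyl ketone in additive-free THF, by the ring C–O bond lying close to the nodal plane of the carbonyl π system, and by the neutral low-temperature medium. The benzyl ether and the C2 and C3 centres are not affected.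

**Step 10**
Reactants: 16 (3S,3aR,7aS)-3-[4-(benzyloxy)-3-methoxyphenyl]-7a-hydroxyhexahydrofuro[3,4-c]pyran-6-one
Product: 18 2-[(3S,4R,5S)-4-(acetoxymethyl)-5-[4-(benzyloxy)-3-methoxyphenyl]-3-hydroxyoxolan-3-yl]acetic acid, via lithium hydroxy carboxylate 17 (not isolated)
Conditions: LiOH·H2O (1.1 equiv), THF–H2O, 0 °C; evaporate, toluene azeotrope; Ac2O (4 equiv), pyridine, DMAP (5 mol %), 0 °C; water, then cold aqueous citric acid to pH 4
Reagents that add atoms: lithium hydroxide, [Li+].[OH-]; acetic anhydride, CC(=O)OC(C)=O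
Why: Saponification of the δ-lactone followed by O-acetylation of the carboxylate salt, in which the freed primary hydroxyl is acylated much faster than the hindered tertiary one and the acid is kept as its salt until that oxygen is capped, so relactonisation is blocked and no stereocentre is involved.

**Step 11**
Reactants: 18 2-[(3S,4R,5S)-4-(acetoxymethyl)-5-[4-(benzyloxy)-3-methoxyphenyl]-3-hydroxyoxolan-3-yl]acetic acid
Product: 19 1,3-dioxoisoindolin-2-yl 2-[(3S,4R,5S)-4-(acetoxymethyl)-5-[4-(benzyloxy)-3-methoxyphenyl]-3-hydroxyoxolan-3-yl]acetate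
Conditions: N-hydroxyphthalimide (1.1 equiv), N,N′-diisopropylcarbodiimide (1.1 equiv), DMAP (5 mol %), CH2Cl2, rt
Reagents that add atoms: N-hydroxyphthalimide, ON1C(=O)c2ccccc2C1=O
Why: Steglich-type carbodiimide esterification, in which the acidic N-hydroxy imide intercepts the O-acylisourea faster than the hindered tertiary hydroxyl can, giving the redox-active ester.

**Step 12**
Reactants: 20 4-iodo-2-methoxyphenol
Product: 21 1-(benzyloxy)-4-iodo-2-methoxybenzene
Conditions: BnBr (1.1 equiv), K2CO3 (1.5 equiv), DMF, rt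
Reagents that add atoms: benzyl bromide, BrCc1ccccc1
Why: Williamson ether synthesis on the phenoxide gives the same benzyl protection as on the other ring, so one final operation can free both phenols.

**Step 13**
Reactants: 19 1,3-dioxoisoindolin-2-yl 2-[(3S,4R,5S)-4-(acetoxymethyl)-5-[4-(benzyloxy)-3-methoxyphenyl]-3-hydroxyoxolan-3-yl]acetate; 21 1-(benzyloxy)-4-iodo-2-methoxybenzene
Product: 22 [(2S,3R,4S)-2-[4-(benzyloxy)-3-methoxyphenyl]-4-{[4-(benzyloxy)-3-methoxyphenyl]methyl}-4-hydroxyoxolan-3-yl]methyl acetate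
Conditions: NiBr2(4,4′-di-tert-butyl-2,2′-bipyridine) (10 mol %), Zn (2 equiv), N,N-dimethylacetamide, rt
Reagents that add atoms: none
Why: Nickel-catalysed decarboxylative cross-electrophile coupling, in which single-electron reduction of the N-acyloxyphthalimide expels CO2 to leave a primary carbon radical that has no β-hydrogen on the quaternary C4 and is joined to the aryl group delivered by nickel from the aryl iodide, forming the benzylic C–C bond without touching a stereocentre, the acetate or the free tertiary alcohol.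

**Step 14**
Reactants: 22 [(2S,3R,4S)-2-[4-(benzyloxy)-3-methoxyphenyl]-4-{[4-(benzyloxy)-3-methoxyphenyl]methyl}-4-hydroxyoxolan-3-yl]methyl acetate
Product: 23 olivil monoacetate, [(2S,3R,4S)-4-hydroxy-2-(4-hydroxy-3-methoxyphenyl)-4-[(4-hydroxy-3-methoxyphenyl)methyl]oxolan-3-yl]methyl acetate
Conditions: H2 (1 atm), 10% Pd/C, EtOAc, rt; stopped as soon as both benzyl groups are gone
Reagents that add atoms: none
Why: Catalytic hydrogenolysis cleaves the two aryl benzyl ethers much faster than the dialkyl benzylic C2–O1 bond, and the acetate and tertiary alcohol are inert, so both phenols should be released to give the target.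

**Compound list**

1 | ethynyltrimethylsilane | C#C[Si](C)(C)C | starting material
2 | 2-[(tert-butyldimethylsilyl)oxy]-N-methoxy-N-methylacetamide | CON(C)C(=O)CO[Si](C)(C)C(C)(C)C | starting material
3 | lithium (trimethylsilyl)acetylide | [Li]C#C[Si](C)(C)C | intermediate (not isolated)
4 | 1-[(tert-butyldimethylsilyl)oxy]-4-(trimethylsilyl)but-3-yn-2-one | C[Si](C)(C)C#CC(=O)CO[Si](C)(C)C(C)(C)C | intermediate
5 | (2S)-1-[(tert-butyldimethylsilyl)oxy]-4-(trimethylsilyl)but-3-yn-2-ol | C[Si](C)(C)C#C[C@H](O)CO[Si](C)(C)C(C)(C)C | intermediate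
6 | (2S)-1-[(tert-butyldimethylsilyl)oxy]-4-(trimethylsilyl)but-3-yn-2-yl methanesulfonate | C[Si](C)(C)C#C[C@H](OS(C)(=O)=O)CO[Si](C)(C)C(C)(C)C | intermediate
7 | 4-(benzyloxy)-3-methoxybenzaldehyde | COc1cc(C=O)ccc1OCc1ccccc1 | starting material
8 | (P)-[4-[(tert-butyldimethylsilyl)oxy]-1-(trimethylsilyl)buta-1,2-dien-1-yl]indium iodide methanesulfonate | C[Si](C)(C)C([In](I)OS(C)(=O)=O)=[C@]=C([H])CO[Si](C)(C)C(C)(C)C | intermediate (not isolated)
9 | (1S,2R)-1-[4-(benzyloxy)-3-methoxyphenyl]-2-{[(tert-butyldimethylsilyl)oxy]methyl}-4-(trimethylsilyl)but-3-yn-1-ol | O[C@H](c1ccc(OCc2ccccc2)c(OC)c1)[C@H](C#C[Si](C)(C)C)CO[Si](C)(C)C(C)(C)C | intermediate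
10 | (1S,2R)-1-[4-(benzyloxy)-3-methoxyphenyl]-2-{[(tert-butyldimethylsilyl)oxy]methyl}but-3-yn-1-ol | O[C@H](c1ccc(OCc2ccccc2)c(OC)c1)[C@H](C#C)CO[Si](C)(C)C(C)(C)C | intermediate
11 | (4R,5S)-5-[4-(benzyloxy)-3-methoxyphenyl]-4-{[(tert-butyldimethylsilyl)oxy]methyl}oxolan-3-one | O=C1CO[C@H](c2ccc(OCc3ccccc3)c(OC)c2)[C@H]1CO[Si](C)(C)C(C)(C)C | intermediate
12 | (4R,5S)-5-[4-(benzyloxy)-3-methoxyphenyl]-4-(hydroxymethyl)oxolan-3-one | O=C1CO[C@H](c2ccc(OCc3ccccc3)c(OC)c2)[C@H]1CO | intermediate
13 | bromoacetyl bromide | BrCC(Br)=O | starting material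
14 | [(2S,3R)-2-[4-(benzyloxy)-3-methoxyphenyl]-4-oxooxolan-3-yl]methyl bromoacetate | O=C1CO[C@H](c2ccc(OCc3ccccc3)c(OC)c2)[C@H]1COC(=O)CBr | intermediate
15 | diiodosamarium enolate of 14 (O-bound trivalent samarium on the acetate enolate) | O=C1CO[C@H](c2ccc(OCc3ccccc3)c(OC)c2)[C@H]1COC(=C)O[Sm](I)I | intermediate (not isolated)
16 | (3S,3aR,7aS)-3-[4-(benzyloxy)-3-methoxyphenyl]-7a-hydroxyhexahydrofuro[3,4-c]pyran-6-one (cis-fused; hydroxyl on the fusion carbon) | O=C1C[C@@]2(O)CO[C@H](c3ccc(OCc4ccccc4)c(OC)c3)[C@H]2CO1 | intermediate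
17 | lithium 2-[(3S,4R,5S)-5-[4-(benzyloxy)-3-methoxyphenyl]-3-hydroxy-4-(hydroxymethyl)oxolan-3-yl]acetate | [Li+].[O-]C(=O)C[C@@]1(O)CO[C@H](c2ccc(OCc3ccccc3)c(OC)c2)[C@H]1CO | intermediate (not isolated)
18 | 2-[(3S,4R,5S)-4-(acetoxymethyl)-5-[4-(benzyloxy)-3-methoxyphenyl]-3-hydroxyoxolan-3-yl]acetic acid | OC(=O)C[C@@]1(O)CO[C@H](c2ccc(OCc3ccccc3)c(OC)c2)[C@H]1COC(C)=O | intermediate
19 | 1,3-dioxoisoindolin-2-yl 2-[(3S,4R,5S)-4-(acetoxymethyl)-5-[4-(benzyloxy)-3-methoxyphenyl]-3-hydroxyoxolan-3-yl]acetate | O=C(C[C@@]1(O)CO[C@H](c2ccc(OCc3ccccc3)c(OC)c2)[C@H]1COC(C)=O)ON1C(=O)c2ccccc2C1=O | intermediate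
20 | 4-iodo-2-methoxyphenol | COc1cc(I)ccc1O | starting material
21 | 1-(benzyloxy)-4-iodo-2-methoxybenzene | COc1cc(I)ccc1OCc1ccccc1 | intermediate
22 | [(2S,3R,4S)-2-[4-(benzyloxy)-3-methoxyphenyl]-4-{[4-(benzyloxy)-3-methoxyphenyl]methyl}-4-hydroxyoxolan-3-yl]methyl acetate | COc1cc(C[C@@]2(O)CO[C@H](c3ccc(OCc4ccccc4)c(OC)c3)[C@H]2COC(C)=O)ccc1OCc1ccccc1 | intermediate
23 | olivil monoacetate, [(2S,3R,4S)-4-hydroxy-2-(4-hydroxy-3-methoxyphenyl)-4-[(4-hydroxy-3-methoxyphenyl)methyl]oxolan-3-yl]methyl acetate | COc1cc(C[C@@]2(O)CO[C@H](c3ccc(O)c(OC)c3)[C@H]2COC(C)=O)ccc1O | target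

**Step count.** Total: 14 steps. Longest linear sequence: 13 steps (steps 1–11, 13 and 14); step 12 is a one-step side branch.

**Steps most likely to fail**

1. Step 9 (key step). Electron transfer to the ketone (ketyl formation, then pinacol coupling, simple reduction or opening of the ring C–O bond) or base-type loss of the β-acyloxy tether could compete with the aldol closure. The fallback leaves the tether idea and installs the same C4 centre through an epoxide; it sets out from silyl ketone 11 and returns at 22. Wittig methylenation of 11 (Ph3P=CH2 from Ph3PCH3Br and KOt-Bu, THF, 0 °C) should give the exocyclic alkene tert-butyl{[(2S,3R)-2-[4-(benzyloxy)-3-methoxyphenyl]-4-methylideneoxolan-3-yl]methoxy}dimethylsilane F1. Epoxidation with mCPBA/NaHCO3 in CH2Cl2 should occur on the face away from the adjacent silyloxymethyl group and give the spiro-epoxide F2, with the oxirane oxygen trans to CH2O and its CH2 cis. [4-(Benzyloxy)-3-methoxyphenyl]magnesium chloride F3, made from iodide 21 with i-PrMgCl·LiCl, should open F2 at the oxirane CH2 under CuI catalysis (THF, −30 °C) to the silyl-protected tertiary alcohol F4. TBAF then frees the diol F5 (O,O′-dibenzylolivil), and Ac2O/pyridine at 0 °C acetylates only the primary hydroxyl to rejoin the route at 22.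

2. Step 13. Capture of the hindered, neopentyl-type primary radical by nickel may be slow, so that radical reduction, aryl homocoupling or hydrolysis of the active ester takes over. The fallback replaces the reductive coupling of two electrophiles by a coupling with a preformed aryl nucleophile; it sets out from acid 18 and returns at 22. Esterification of 18 with N-hydroxytetrachlorophthalimide (N,N′-diisopropylcarbodiimide, CH2Cl2) gives the tetrachlorophthalimide ester F6. F6 is then coupled with purchased [4-(benzyloxy)-3-methoxyphenyl]boronic acid in a nickel-catalysed decarboxylative Suzuki-type arylation (NiCl2·6H2O, bathophenanthroline, Et3N, dioxane–DMF, 75 °C) to give 22.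

3. Step 10. Activation of the carboxylate by the anhydride, followed by attack of a not-yet-acetylated primary hydroxyl, or acid-promoted ring closure during work-up, would reclose the lactone. The fallback masks the carboxyl group before acylation; it sets out from lithium salt 17 (generated from 16 as in step 10) and returns at 18. Alkylation of the carboxylate with allyl bromide (DMF, Bu4NI cat.) gives the hydroxy allyl ester F7. Ac2O/pyridine converts it into the acetoxy allyl ester F8, and Pd(PPh3)4 with morpholine removes the allyl group under neutral conditions to deliver 18.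

**Further compounds**

F1 | step 9 | tert-butyl{[(2S,3R)-2-[4-(benzyloxy)-3-methoxyphenyl]-4-methylideneoxolan-3-yl]methoxy}dimethylsilane | C=C1CO[C@H](c2ccc(OCc3ccccc3)c(OC)c2)[C@H]1CO[Si](C)(C)C(C)(C)C
F2 | step 9 | tert-butyl{[(3R,6S,7R)-6-[4-(benzyloxy)-3-methoxyphenyl]-1,5-dioxaspiro[2.4]heptan-7-yl]methoxy}dimethylsilane | C1[C@@]2(O1)CO[C@H](c3ccc(OCc4ccccc4)c(OC)c3)[C@H]2CO[Si](C)(C)C(C)(C)C
F3 | step 9 | [4-(benzyloxy)-3-methoxyphenyl]magnesium chloride | COc1cc([Mg]Cl)ccc1OCc1ccccc1
F4 | step 9 | (3S,4R,5S)-5-[4-(benzyloxy)-3-methoxyphenyl]-3-{[4-(benzyloxy)-3-methoxyphenyl]methyl}-4-{[(tert-butyldimethylsilyl)oxy]methyl}oxolan-3-ol | COc1cc(C[C@@]2(O)CO[C@H](c3ccc(OCc4ccccc4)c(OC)c3)[C@H]2CO[Si](C)(C)C(C)(C)C)ccc1OCc1ccccc1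
F5 | step 9 | (3S,4R,5S)-5-[4-(benzyloxy)-3-methoxyphenyl]-3-{[4-(benzyloxy)-3-methoxyphenyl]methyl}-4-(hydroxymethyl)oxolan-3-ol | COc1cc(C[C@@]2(O)CO[C@H](c3ccc(OCc4ccccc4)c(OC)c3)[C@H]2CO)ccc1OCc1ccccc1
F6 | step 13 | 4,5,6,7-tetrachloro-1,3-dioxoisoindolin-2-yl 2-[(3S,4R,5S)-4-(acetoxymethyl)-5-[4-(benzyloxy)-3-methoxyphenyl]-3-hydroxyoxolan-3-yl]acetate | O=C(C[C@@]1(O)CO[C@H](c2ccc(OCc3ccccc3)c(OC)c2)[C@H]1COC(C)=O)ON1C(=O)c2c(Cl)c(Cl)c(Cl)c(Cl)c2C1=O
F7 | step 10 | prop-2-en-1-yl 2-[(3S,4R,5S)-5-[4-(benzyloxy)-3-methoxyphenyl]-3-hydroxy-4-(hydroxymethyl)oxolan-3-yl]acetate | C=CCOC(=O)C[C@@]1(O)CO[C@H](c2ccc(OCc3ccccc3)c(OC)c2)[C@H]1CO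
F8 | step 10 | prop-2-en-1-yl 2-[(3S,4R,5S)-4-(acetoxymethyl)-5-[4-(benzyloxy)-3-methoxyphenyl]-3-hydroxyoxolan-3-yl]acetate | C=CCOC(=O)C[C@@]1(O)CO[C@H](c2ccc(OCc3ccccc3)c(OC)c2)[C@H]1COC(C)=O
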